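3 concentrations are asked, and I have the readings of 2 earlier runs to answer from.

| setting | delta | alpha | flask |
|---|---|---|---|
| starting material | 0.81 M | 0.81 M | 0.81 M |
| coupling partner | 0.70 equiv | 1.6 equiv | 1.05 equiv |
| remark | run made earlier | run made earlier |  |
| time |  |  | 8.0 h |

- delta (time / h: first product / %, starting material / %, double product / %): 0.667: 14.1, 83.0, 3.9; 1.33: 20.5, 73.1, 7.3; 2.00: 24.7, 65.1, 8.3; 3.00: 28.8, 56.7, 9.4; 4.00: 33.2, 53.4, 8.2; 5.00: 35.7, 51.2, 8.3
- alpha (time / h: first product / %, starting material / %, double product / %): 0.417: 18.1, 75.9, 8.4; 0.667: 20.7, 65.3, 12.4; 0.833: 23.5, 59.7, 16.6; 1.33: 26.3, 46.8, 23.3; 2.00: 31.6, 38.0, 29.8; 3.00: 35.8, 25.3, 32.2; 5.00: 41.5, 18.1, 33.0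

(standard deviation of a reading: 1 percentage point)

- concentration of first product at 8.0 h, in M
- concentration of starting material at 8.0 h, in M
- concentration of double product at 8.0 h, in M



I assume starting material is lost at rate k·c(starting material)·c(coupling partner). Each starting material lost takes one partner and each double product one more, so s, the partner used per starting material lost, is one plus double product over starting material lost. With a the fraction left, e the equivalents and d = e − s, the rate integrates to

a = d / (e·exp(d·k·c(starting material, charged)·t) − s)

At the last readings s is 1.17 in delta and 1.40 in alpha. Solving for k gives 1.49 × 10⁻⁴ L mol⁻¹ s⁻¹ and 1.54 × 10⁻⁴ L mol⁻¹ s⁻¹. I carry their mean, the coupling constant (a second-order rate constant) 1.52 × 10⁻⁴ L mol⁻¹ s⁻¹.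

The ladder begins with this flask's coupling time at its charges, 1/(k·c(starting material)·e) = 2.15 h, shorter than 3.00 h. Next, in the alpha run, the double product readings level off: 32.2% at 3.00 h and 33.0% at 5.00 h. Last comes a shortfall in the balance of the alpha readings, 7.40% at the last of them.

Interpolating s by equivalents gives 1.26, so my reckoning leaves 0.224 M of starting material. The forecast says 0.36 M of first product, 0.24 M of starting material and 0.15 M of double product, noting: "Mass balance is about 93–95%." Its starting material stands above my reckoning.

The flask gives 0.382 M of first product, 0.214 M of starting material and 0.115 M of double product, so the forecast's double product is 1.30 times the flask's.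

    coupling partner + first product ⇌ double product (K = 2.00 L mol⁻¹, k = 4.30 × 10⁻⁴ L mol⁻¹ s⁻¹)
    starting material + coupling partner → first product (k = 1.60 × 10⁻⁴ L mol⁻¹ s⁻¹)
    starting material → decomposition product (k = 7.00 × 10⁻⁸ s⁻¹)
    first product ⇌ isomer of the product (K = 11.0, k = 1.20 × 10⁻⁵ s⁻¹)

In this flask at 8.00 h, each step taken net, first product is still made 1.48 times faster than it is used up, while double product has gone from 17.4% of the starting material charged at 4.00 h to 14.2%. With 16% of the partner's charge left, k gives a coupling time of 13.1 h, longer than 8.0 h.

In a second flask with 0.49 M of starting material, equivalents and time held, k and s give 0.174 M left. The computed flask has 0.165 M.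

Readings and results were generated by integration for an exercise, and the scatter is random.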